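## Analysis of the target

The target (21) is a flavone: a chromen-4-one, made of benzene ring A fused to pyranone ring C, that carries an aryl group (ring B) at C2. Ring A is hexasubstituted. Hydroxyls at C5 and C7 alternate with methoxyls at C6 and C8, and the two remaining positions are the fusion atoms C4a and C8a. Ring C bears a methoxyl at C3 and ring B is a 2',5'-dihydroxy-4'-methoxyphenyl group, so the only ring C–H bonds are at C3' and C6'. There is no stereocentre, so the whole problem is one of constitution. The sensitive parts are the para-hydroquinone of ring B (air and base turn it into a quinone), the very electron-rich ring A, and the pyranone, which nucleophiles can open at C2. The difficulty is twofold: four methyl groups and four hydrogens must be placed on eight oxygens without a late selective methylation or demethylation, and the C4a–C4 bond must be made at a carbon flanked by two oxygen-bearing carbons. The strategy rests on two features. C4 is a single carbonyl carbon between C4a of ring A and the C3=C2 unit that carries ring B, so it can come from carbon monoxide. And as long as ring C is open, ring A is symmetrical about the axis through C4a and C7 (the C5 and C8a oxygens are equivalent, as are the C6 and C8 methoxyls), so a symmetrical ring A iodide can close ring C through either flanking oxygen.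

## Retrosynthetic reasoning

**21 from 20.** The four O–benzyl bonds are cut last. Throughout the route, an oxygen that ends as methoxyl is a methyl ether and an oxygen that ends as hydroxyl is a benzyl ether or an acetate, so no selective methylation is ever needed. The hydroquinone and the phenols then appear only in the final step, under reducing conditions.

**20 from 19 from 16 from 15.** The O–CH3 bond at C3 is cut, then the C3–O bond. The ring C closure chosen below leaves hydrogen at C3, so the 3-oxygen has to be put in afterwards. In 16 this hydrogen is the only one on ring C and sits next to the C4 carbonyl, so an amide base can remove it; the carbanion is converted through boron into the hydroxyl of 19. That hydroxyl is the only free one in 19 and is methylated to 20. The deprotonation tolerates no free phenol, which is why the chelated 5-hydroxyl of 15 is benzylated first to give 16.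

**15 from 6, 11 and 12.** Three bonds are cut together: C4a–C4, C4–C3 and O1–C2. This divides the molecule into its two aromatic halves and a one-carbon unit, and each half already carries its full oxygen pattern. The forward reaction has to insert carbon monoxide (12) between the aryl iodide 6 and the terminal alkyne 11, free a phenol from its acetate, and close the six-membered ring. Because 6 is symmetrical, either acetoxy group may supply O1 and the other one becomes the 5-hydroxyl. The oxygen that becomes O7 takes no part; it stays as the benzyl ether it already is from the ring A synthesis, so only the two oxygens next to iodine are acetates.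

**6 from 5 from 4.** The acetyl groups and then the C–I bond are cut. Diol 4 has a single ring hydrogen, between the two hydroxyls, so iodination has no regiochemical choice. Acetylation then gives the iodide a stable, storable form.

**4 from 3 from 2 from 1.** The two C–OH bonds go back to C–Br and then to C–H. Syringol (1) already contains the methoxy–oxygen–methoxy triad of C6, C7 and C8. Once its hydroxyl is benzylated (2), the two positions ortho to the methoxy groups are the reactive ones, and these are where the oxygens of C5 and C8a are needed. The position para to the benzyloxy group, the future C4a, stays free for iodine.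

**11 from 10 from 8 from 7.** The alkyne is cut back to aldehyde 10 by a one-carbon homologation, the formyl group is removed to give 8, and the benzyl ethers are removed to give methoxyhydroquinone (7). In 8 only one position is ortho to one alkoxy group and para to another, and formylation there gives the 2',5'-dioxygen-4'-methoxy pattern of ring B.

## Alternatives that were turned down

**Alternative 1:** The C3–C4 bond of the 3-hydroxychroman-4-one A1 is cut. The precursor is dialdehyde A2, a ring A salicylaldehyde whose phenolic oxygen carries the CH(aryl)–CHO unit of ring B. In the forward step, an N-heterocyclic carbene from a triazolium salt and an amidine base would add to the aromatic aldehyde, and the acyl anion equivalent would attack the aliphatic aldehyde in an intramolecular crossed benzoin reaction.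
- For it: the closure is metal-free and brings the 3-oxygen with it. On this point it is stronger than the chosen route, which spends a separate C–H oxidation on C3.
- Against it: the carbene must choose the aromatic aldehyde, which in A2 is flanked by two ortho oxygens and is the more hindered and less electrophilic of the two. Addition to the aliphatic aldehyde would put the ketone at C3 and the hydroxyl at C4.
- The aliphatic aldehyde of A2 is both α-aryl and α-aryloxy, so it enolises easily and can expel the ring A phenoxide.
- A1 forms as a diastereomer mixture whose two stereocentres are then destroyed: it must still be dehydrogenated across C2–C3 and methylated. That is the same two steps the chosen route spends on C3.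
- A2 needs formylation of a pentaoxygenated phenol and O-alkylation of a hindered phenol with a fragile aldehyde equivalent, so it is longer and less convergent.
- In place of the built-in 3-oxygen, the chosen route offers two stable precursors (6 and 11) and closure directly at the flavone oxidation level.

**Alternative 2:** Ring B is cut across C1'–C2', C2'–C3' and C5'–C6' and built last on a finished chromone. The 2-ethynylchromone A4 is heated with the chromium carbene complex (CO)5Cr=C(OMe)C(OMe)=CH2, A5, and Dötz benzannulation gives phenol A3.
- For it: the regiochemistry with a terminal alkyne is dependable (the alkyne substituent ends next to the new phenol), and the 2'-hydroxyl comes out free.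
- Against it: A3 has a methyl ether on the 5'-oxygen, because the carbene carbon brings its methoxy group into the ring. The target has a hydroxyl there next to the 4'-methoxyl, so one methyl ether out of five would have to be cleaved. Nothing in the structure directs that; Lewis acids would attack the ethers next to the carbonyl first.
- The sequence uses stoichiometric chromium and a labile vinylcarbene complex at the very end, and the oxidants normally used to remove chromium threaten the electron-rich phenol.
- A4 contains all of hexasubstituted ring A and ring C with its 3-methoxyl, so the hard part of the synthesis is still unsolved.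
- The chosen route is shorter, and its ring B carries both future hydroxyls as benzyl ethers, distinct from the 4'-methoxyl, from the first step.

**Alternative 3:** The O1–C8a bond is cut. The precursor is the 1,3-diketone A7, with a 4-benzyloxy-2,6-dibromo-3,5-dimethoxybenzoyl group on one side and a methoxyl on the central carbon. In the forward step, a copper-catalysed Ullmann-type O-arylation (phenanthroline ligand, carbonate base) lets the enolate oxygen of the ring B ketone displace one of the two equivalent bromines, giving A6.
- For it: the 3-methoxyl is present from the start, so no late functionalisation of C3 is needed. This is stronger than the chosen route. It also uses the symmetry of ring A in the same way and needs no gas.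
- Against it: A6 has bromine at C5 where the target has hydroxyl. A second C–O bond must then be made at the most hindered position, between the carbonyl and a methoxy group, under conditions that expose the pyranone to hydroxide.
- The aroyl group of A7 has two ortho bromines; it is twisted out of conjugation and hard to assemble by Claisen-type acylation. The 2-methoxy-1,3-diketone may also undergo retro-Claisen cleavage under hot carbonate.
- The chosen route gets the 5-hydroxyl for free from the acetate not used in ring closure. It makes the C4a–C4 bond by insertion of palladium into a C–I bond, where ortho substituents hinder less than in a carbonyl addition. It pays for this with two steps for the 3-oxygen.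

Key step: step 9

Remark: the oxygen at C7 is carried through the key step as its benzyl ether. In the twofold reactions (dibromination, double hydroxylation, diacetylation, dibenzylation) the half-reacted species counts as a stage of the same step and gets no number.

## Route

### Ring A iodide

Step 1
Reactants: 1 2,6-dimethoxyphenol (syringol)
Product: 2 2-(benzyloxy)-1,3-dimethoxybenzene
Conditions: BnBr, K2CO3, DMF, 60 °C
Reagents that add atoms: benzyl bromide, BrCc1ccccc1
Why: Williamson ether synthesis on the phenoxide; the benzyl group stays on this oxygen (the later O7) to the last step and stops the free phenol from directing substitution to its para position.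

Step 2
Reactants: 2 2-(benzyloxy)-1,3-dimethoxybenzene
Product: 3 3-(benzyloxy)-1,5-dibromo-2,4-dimethoxybenzene
Conditions: NBS (2.1 equiv), MeCN, 0 °C → rt, dark
Reagents that add atoms: N-bromosuccinimide, O=C1CCC(=O)N1Br
Why: Electrophilic aromatic bromination; as in 1,2,3-trimethoxybenzene, the central alkoxy group is twisted out of conjugation, so both bromines should enter ortho to the outer methoxy groups and the position para to the benzyloxy group should stay free.

Step 3
Reactants: 3 3-(benzyloxy)-1,5-dibromo-2,4-dimethoxybenzene
Product: 4 5-(benzyloxy)-4,6-dimethoxybenzene-1,3-diol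
Conditions: Pd2(dba)3 (2 mol %), tBuXPhos (8 mol %), KOH, dioxane–H2O, 100 °C, argon; then aq. HCl
Reagents that add atoms: potassium hydroxide, [K+].[OH-]
Why: Palladium-catalysed hydroxylation of aryl bromides (C–O cross-coupling with hydroxide); the bulky biarylphosphine favours C–O reductive elimination over diaryl ether formation, and the benzyl and methyl ethers are inert to hot hydroxide.

Step 4
Reactants: 4 5-(benzyloxy)-4,6-dimethoxybenzene-1,3-diol
Product: 5 5-(benzyloxy)-2-iodo-4,6-dimethoxybenzene-1,3-diol
Conditions: NIS (1.05 equiv), MeCN, 0 °C, dark, argon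
Reagents that add atoms: N-iodosuccinimide, O=C1CCC(=O)N1I
Why: Electrophilic iodination of a resorcinol; the only ring hydrogen lies ortho to both hydroxyls and para to the benzyloxy group, so there is no regiochemical choice, and the mild iodonium source at low temperature limits oxidation of the electron-rich ring.

Step 5
Reactants: 5 5-(benzyloxy)-2-iodo-4,6-dimethoxybenzene-1,3-diol
Product: 6 5-(benzyloxy)-2-iodo-4,6-dimethoxy-1,3-phenylene diacetate
Conditions: Ac2O, pyridine, DMAP (cat.), CH2Cl2, rt
Reagents that add atoms: acetic anhydride, CC(=O)OC(C)=O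
Why: DMAP-catalysed O-acylation of both phenols; the acetates make the iodide stable to air and are the groups the secondary amine removes in the key step.

### Ring B alkyne

Step 6
Reactants: 7 methoxyhydroquinone (2-methoxybenzene-1,4-diol)
Product: 8 1,4-bis(benzyloxy)-2-methoxybenzene
Conditions: BnBr, K2CO3, DMF, 60 °C, argon
Reagents that add atoms: benzyl bromide, BrCc1ccccc1
Why: Twofold Williamson ether synthesis; working under argon keeps the hydroquinone dianion from oxidising, and the benzyl ethers mark the two oxygens that end as the 2'- and 5'-hydroxyls.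

Step 7
Reactants: 8 1,4-bis(benzyloxy)-2-methoxybenzene
Product: 10 2,5-bis(benzyloxy)-4-methoxybenzaldehyde, via iminium chloride 9 (not isolated)
Conditions: POCl3, DMF, 0 → 70 °C; then ice-water
Reagents that add atoms: N,N-dimethylformamide, CN(C)C=O; water, O (POCl3, O=P(Cl)(Cl)Cl, supplies only the chloride counter-ion of 9)
Why: Vilsmeier–Haack formylation; the chloroiminium ion should attack the one position that is ortho to one alkoxy group and para to another (the pattern known from 1,2,4-trialkoxybenzenes), and water hydrolyses iminium salt 9 to the aldehyde.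

Step 8
Reactants: 10 2,5-bis(benzyloxy)-4-methoxybenzaldehyde
Product: 11 1,4-bis(benzyloxy)-2-ethynyl-5-methoxybenzene
Conditions: dimethyl (1-diazo-2-oxopropyl)phosphonate, K2CO3, MeOH–THF, rt
Reagents that add atoms: dimethyl (1-diazo-2-oxopropyl)phosphonate, COP(=O)(OC)C(=[N+]=[N-])C(C)=O
Why: Seyferth–Gilbert homologation in its Ohira–Bestmann form; methanolysis frees the diazomethylphosphonate anion, which adds to the aldehyde, loses dimethyl phosphate and then nitrogen, and the alkylidene carbene rearranges by 1,2-hydrogen shift to the terminal alkyne under conditions that leave the benzyl ethers alone.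

### Key step and completion

Step 9
Reactants: 6 5-(benzyloxy)-2-iodo-4,6-dimethoxy-1,3-phenylene diacetate; 11 1,4-bis(benzyloxy)-2-ethynyl-5-methoxybenzene; 12 carbon monoxide
Product: 15 7-(benzyloxy)-2-[2,5-bis(benzyloxy)-4-methoxyphenyl]-5-hydroxy-6,8-dimethoxy-4H-chromen-4-one, via ynone diacetate 13 (not isolated), via diethylamino enone 14 (not isolated)
Conditions: PdCl2(PPh3)2 (5 mol %), dppp (5 mol %), CO (3 bar), Et2NH–THF, 50 °C
Reagents that add atoms: carbon monoxide (12), [C-]#[O+] (diethylamine, CCNCC, adds atoms to intermediate 14 only)
Why: This is the palladium-catalysed carbonylative annulation of o-iodophenyl acetates with terminal alkynes, a carbonylative Sonogashira coupling followed by amine-mediated ring closure. Zerovalent palladium, formed in the flask from PdCl2(PPh3)2, inserts into the C–I bond of 6, CO inserts to give the aroylpalladium species, and alkynylation by 11 with reductive elimination gives ynone 13, which forms C4a–C4 and C4–C3. Et2NH then cleaves both aryl acetates as N,N-diethylacetamide and adds to the β-carbon of the ynone to give enaminone 14. One phenol oxygen attacks that β-carbon and Et2NH leaves, which forms O1–C2 and closes ring C by a 6-endo-trig addition–elimination; no stereocentre arises. The step needs CO insertion to outrun direct alkynylation, which would end in a benzofuran: the electron-rich aryl group migrates readily to CO, the two ortho substituents slow the direct coupling, and CO pressure supports insertion. It needs six-membered (flavone) and not five-membered (aurone) closure: in 14 the β-carbon is the only electrophilic site, so the 5-exo path to the α-carbon is shut. The two acetoxy groups next to iodine are equivalent by the mirror plane through the C–I and C–OBn bonds, so either becomes O1 and the other becomes the 5-hydroxyl, and the benzyl and methyl ethers are inert.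

Step 10
Reactants: 15 7-(benzyloxy)-2-[2,5-bis(benzyloxy)-4-methoxyphenyl]-5-hydroxy-6,8-dimethoxy-4H-chromen-4-one
Product: 16 5,7-bis(benzyloxy)-2-[2,5-bis(benzyloxy)-4-methoxyphenyl]-6,8-dimethoxy-4H-chromen-4-one
Conditions: BnBr, K2CO3, KI (cat.), DMF, 70 °C
Reagents that add atoms: benzyl bromide, BrCc1ccccc1
Why: Williamson ether synthesis on the 5-hydroxyl, the only acidic group; its hydrogen bond to the C4 carbonyl lowers its reactivity, hence the heating and the iodide catalyst, and capping it is required before the strong base of step 11.

Step 11
Reactants: 16 5,7-bis(benzyloxy)-2-[2,5-bis(benzyloxy)-4-methoxyphenyl]-6,8-dimethoxy-4H-chromen-4-one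
Product: 19 5,7-bis(benzyloxy)-2-[2,5-bis(benzyloxy)-4-methoxyphenyl]-3-hydroxy-6,8-dimethoxy-4H-chromen-4-one, via 3-lithioflavone 17 (not isolated), via flavone-3-boronate 18 (not isolated)
Conditions: LiN(iPr)2 (1.5 equiv), THF, −78 °C; B(OMe)3, −78 → 0 °C; AcOH, 30% H2O2, 0 °C → rt
Reagents that add atoms: hydrogen peroxide, OO (trimethyl borate, COB(OC)OC, adds atoms to intermediate 18 only)
Why: Carbonyl-directed lithiation of the flavone C3–H, borylation of the vinyllithium and oxidative boron-to-oxygen 1,2-migration, the known route from flavones to flavonols; C3–H is the only hydrogen on ring C, and trapping at −78 °C should keep 17 from opening to an ynone phenoxide.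

Step 12
Reactants: 19 5,7-bis(benzyloxy)-2-[2,5-bis(benzyloxy)-4-methoxyphenyl]-3-hydroxy-6,8-dimethoxy-4H-chromen-4-one
Product: 20 5,7-bis(benzyloxy)-2-[2,5-bis(benzyloxy)-4-methoxyphenyl]-3,6,8-trimethoxy-4H-chromen-4-one
Conditions: MeI, K2CO3, acetone, reflux
Reagents that add atoms: iodomethane, CI
Why: O-methylation (Williamson) of the flavonol hydroxyl, which is the only free hydroxyl in 19, so no selectivity question arises.

Step 13
Reactants: 20 5,7-bis(benzyloxy)-2-[2,5-bis(benzyloxy)-4-methoxyphenyl]-3,6,8-trimethoxy-4H-chromen-4-one
Product: 21 5,7,2',5'-tetrahydroxy-3,6,8,4'-tetramethoxyflavone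
Conditions: H2 (1 atm), Pd/C (10% palladium on carbon), EtOAc–MeOH, rt; filtration and concentration under argon
Reagents that add atoms: none
Why: Catalytic hydrogenolysis of the four benzyl aryl ethers; the tetrasubstituted C2=C3 bond of the 3-methoxyflavone is a vinylogous ester and should not be reduced at atmospheric pressure, and the reducing medium protects the new hydroquinone.

## Compound list

1 | 2,6-dimethoxyphenol (syringol) | COc1cccc(OC)c1O | starting material
2 | 2-(benzyloxy)-1,3-dimethoxybenzene | COc1cccc(OC)c1OCc1ccccc1 | intermediate
3 | 3-(benzyloxy)-1,5-dibromo-2,4-dimethoxybenzene | COc1c(Br)cc(Br)c(OC)c1OCc1ccccc1 | intermediate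
4 | 5-(benzyloxy)-4,6-dimethoxybenzene-1,3-diol | COc1c(O)cc(O)c(OC)c1OCc1ccccc1 | intermediate
5 | 5-(benzyloxy)-2-iodo-4,6-dimethoxybenzene-1,3-diol | COc1c(O)c(I)c(O)c(OC)c1OCc1ccccc1 | intermediate
6 | 5-(benzyloxy)-2-iodo-4,6-dimethoxy-1,3-phenylene diacetate | COc1c(OC(C)=O)c(I)c(OC(C)=O)c(OC)c1OCc1ccccc1 | intermediate
7 | methoxyhydroquinone (2-methoxybenzene-1,4-diol) | COc1cc(O)ccc1O | starting material
8 | 1,4-bis(benzyloxy)-2-methoxybenzene | COc1cc(OCc2ccccc2)ccc1OCc1ccccc1 | intermediate
9 | [2,5-bis(benzyloxy)-4-methoxybenzylidene]dimethylammonium chloride | COc1cc(OCc2ccccc2)c(C=[N+](C)C)cc1OCc1ccccc1.[Cl-] | intermediate (not isolated)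
10 | 2,5-bis(benzyloxy)-4-methoxybenzaldehyde | COc1cc(OCc2ccccc2)c(C=O)cc1OCc1ccccc1 | intermediate
11 | 1,4-bis(benzyloxy)-2-ethynyl-5-methoxybenzene | COc1cc(OCc2ccccc2)c(C#C)cc1OCc1ccccc1 | intermediate
12 | carbon monoxide | [C-]#[O+] | starting material
13 | 5-(benzyloxy)-2-{3-[2,5-bis(benzyloxy)-4-methoxyphenyl]prop-2-ynoyl}-4,6-dimethoxy-1,3-phenylene diacetate | COc1c(OC(C)=O)c(C(=O)C#Cc2cc(OCc3ccccc3)c(OC)cc2OCc2ccccc2)c(OC(C)=O)c(OC)c1OCc1ccccc1 | intermediate (not isolated)
14 | 1-[4-(benzyloxy)-2,6-dihydroxy-3,5-dimethoxyphenyl]-3-[2,5-bis(benzyloxy)-4-methoxyphenyl]-3-(diethylamino)prop-2-en-1-one (alkene geometry not fixed) | CCN(CC)C(=CC(=O)c1c(O)c(OC)c(OCc2ccccc2)c(OC)c1O)c1cc(OCc2ccccc2)c(OC)cc1OCc1ccccc1 | intermediate (not isolated)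
15 | 7-(benzyloxy)-2-[2,5-bis(benzyloxy)-4-methoxyphenyl]-5-hydroxy-6,8-dimethoxy-4H-chromen-4-one | COc1cc(OCc2ccccc2)c(cc1OCc1ccccc1)-c1cc(=O)c2c(O)c(OC)c(OCc3ccccc3)c(OC)c2o1 | intermediate
16 | 5,7-bis(benzyloxy)-2-[2,5-bis(benzyloxy)-4-methoxyphenyl]-6,8-dimethoxy-4H-chromen-4-one | COc1cc(OCc2ccccc2)c(cc1OCc1ccccc1)-c1cc(=O)c2c(OCc3ccccc3)c(OC)c(OCc3ccccc3)c(OC)c2o1 | intermediate
17 | {5,7-bis(benzyloxy)-2-[2,5-bis(benzyloxy)-4-methoxyphenyl]-6,8-dimethoxy-4-oxo-4H-chromen-3-yl}lithium | COc1cc(OCc2ccccc2)c(-c2oc3c(OC)c(OCc4ccccc4)c(OC)c(OCc4ccccc4)c3c(=O)c2[Li])cc1OCc1ccccc1 | intermediate (not isolated)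
18 | dimethyl {5,7-bis(benzyloxy)-2-[2,5-bis(benzyloxy)-4-methoxyphenyl]-6,8-dimethoxy-4-oxo-4H-chromen-3-yl}boronate | COc1cc(OCc2ccccc2)c(-c2oc3c(OC)c(OCc4ccccc4)c(OC)c(OCc4ccccc4)c3c(=O)c2B(OC)OC)cc1OCc1ccccc1 | intermediate (not isolated)
19 | 5,7-bis(benzyloxy)-2-[2,5-bis(benzyloxy)-4-methoxyphenyl]-3-hydroxy-6,8-dimethoxy-4H-chromen-4-one | COc1cc(OCc2ccccc2)c(-c2oc3c(OC)c(OCc4ccccc4)c(OC)c(OCc4ccccc4)c3c(=O)c2O)cc1OCc1ccccc1 | intermediate
20 | 5,7-bis(benzyloxy)-2-[2,5-bis(benzyloxy)-4-methoxyphenyl]-3,6,8-trimethoxy-4H-chromen-4-one | COc1cc(OCc2ccccc2)c(-c2oc3c(OC)c(OCc4ccccc4)c(OC)c(OCc4ccccc4)c3c(=O)c2OC)cc1OCc1ccccc1 | intermediate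
21 | 5,7,2',5'-tetrahydroxy-3,6,8,4'-tetramethoxyflavone | COc1cc(O)c(-c2oc3c(OC)c(O)c(OC)c(O)c3c(=O)c2OC)cc1O | target

## Step count and least certain steps

Total: 13 steps. Longest linear sequence: 10 steps (steps 1–5 and 9–13). The ring B branch is steps 6–8.

**Step 9 (key step).** The aroylpalladium species is flanked by two ortho oxygens, so alkynylation is slow and several processes can compete:
- capture of the acyl group by Et2NH (aminocarbonylation to the diethylamide);
- direct alkynylation without CO insertion, followed by five-membered closure onto the alkyne;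
- early loss of the acetates, which leaves an electron-rich iodophenoxide that undergoes oxidative addition slowly;
- aurone-type 5-exo closure, if the ynone cyclises as its phenoxide before the amine has added.

Fallback: the carbonyl carbon is brought in as a carboxylic acid derivative, without palladium or CO. The fallback sets out from 5 and 11 and returns at 15.
- Iodo diol 5 is converted with MOMCl and iPr2NEt into 2-(benzyloxy)-5-iodo-1,3-dimethoxy-4,6-bis(methoxymethoxy)benzene F1.
- Alkyne 11 is deprotonated (n-BuLi, THF, −78 °C) and acylated with N-methoxy-N-methylcarbamoyl chloride to the Weinreb ynamide 3-[2,5-bis(benzyloxy)-4-methoxyphenyl]-N-methoxy-N-methylprop-2-ynamide F2.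
- Iodine–lithium exchange on F1 (n-BuLi, THF, −78 °C) and addition of the aryllithium to F2 should give the ynone 1-[4-(benzyloxy)-3,5-dimethoxy-2,6-bis(methoxymethoxy)phenyl]-3-[2,5-bis(benzyloxy)-4-methoxyphenyl]prop-2-yn-1-one F3.
- Et2NH adds to F3 to give the enaminone 1-[4-(benzyloxy)-3,5-dimethoxy-2,6-bis(methoxymethoxy)phenyl]-3-[2,5-bis(benzyloxy)-4-methoxyphenyl]-3-(diethylamino)prop-2-en-1-one F4.
- HCl in MeOH removes both methoxymethyl groups and closes ring C with loss of diethylamine, giving flavone 15.

**Step 3.** After the first hydroxylation the ring is a phenoxide, so the second C–Br bond is more electron-rich and oxidative addition slows. Hydrodebromination, coupling of the phenoxide with remaining bromide to a diaryl ether, and air oxidation of the diphenoxide can then take over.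

Fallback: the oxygen is introduced through boron. Dibromide 3 is borylated twice under Miyaura conditions (B2pin2, PdCl2(dppf), KOAc, dioxane, 90 °C) to 2,2'-[5-(benzyloxy)-4,6-dimethoxy-1,3-phenylene]bis(4,4,5,5-tetramethyl-1,3,2-dioxaborolane) F5. Oxidation of F5 with H2O2 and NaOH in THF–H2O returns to diol 4.

**Step 11.** Three things can go wrong:
- the 3-lithio species 17 can open ring C by β-elimination of the C8a phenoxide if it warms before boron traps it;
- the amide base may deprotonate a benzylic position of a benzyl ether, leading to Wittig rearrangement;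
- lithiation may be incomplete on this crowded, poorly soluble substrate.

Fallback: the oxygen is delivered by an electrophilic oxidant instead of a base. Flavone 16 is epoxidised at C2=C3 with dimethyldioxirane (acetone–CH2Cl2, 0 °C) to the racemic, cis-fused epoxide 4,6-bis(benzyloxy)-1a-[2,5-bis(benzyloxy)-4-methoxyphenyl]-3,5-dimethoxy-1a,7a-dihydro-7H-oxireno[2,3-b]chromen-7-one F6. Acid (p-TsOH, CH2Cl2) opens the epoxide and tautomerisation gives flavonol 19.

**Step 13.** The C2=C3 bond may be reduced on long exposure, the benzyl ether at C5 next to the carbonyl may be cleaved incompletely, and the hydroquinone of ring B may oxidise to the quinone when the catalyst is filtered off in air.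

Fallback: non-reductive, Lewis-acid debenzylation. Compound 20 is treated with BCl3 and pentamethylbenzene as benzyl cation scavenger (CH2Cl2, −78 °C), which should cleave the benzyl ethers and leave the methyl ethers at that temperature, giving 21 directly. No new compound lies on this path (entry F0).

## Further compounds

F1 | step 9 | 2-(benzyloxy)-5-iodo-1,3-dimethoxy-4,6-bis(methoxymethoxy)benzene | COCOc1c(I)c(OCOC)c(OC)c(OCc2ccccc2)c1OC
F2 | step 9 | 3-[2,5-bis(benzyloxy)-4-methoxyphenyl]-N-methoxy-N-methylprop-2-ynamide | CON(C)C(=O)C#Cc1cc(OCc2ccccc2)c(OC)cc1OCc1ccccc1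
F3 | step 9 | 1-[4-(benzyloxy)-3,5-dimethoxy-2,6-bis(methoxymethoxy)phenyl]-3-[2,5-bis(benzyloxy)-4-methoxyphenyl]prop-2-yn-1-one | COCOc1c(C(=O)C#Cc2cc(OCc3ccccc3)c(OC)cc2OCc2ccccc2)c(OCOC)c(OC)c(OCc2ccccc2)c1OC
F4 | step 9 | 1-[4-(benzyloxy)-3,5-dimethoxy-2,6-bis(methoxymethoxy)phenyl]-3-[2,5-bis(benzyloxy)-4-methoxyphenyl]-3-(diethylamino)prop-2-en-1-one (alkene geometry not fixed) | CCN(CC)C(=CC(=O)c1c(OCOC)c(OC)c(OCc2ccccc2)c(OC)c1OCOC)c1cc(OCc2ccccc2)c(OC)cc1OCc1ccccc1
F5 | step 3 | 2,2'-[5-(benzyloxy)-4,6-dimethoxy-1,3-phenylene]bis(4,4,5,5-tetramethyl-1,3,2-dioxaborolane) | COc1c(B2OC(C)(C)C(C)(C)O2)cc(B2OC(C)(C)C(C)(C)O2)c(OC)c1OCc1ccccc1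
F6 | step 11 | 4,6-bis(benzyloxy)-1a-[2,5-bis(benzyloxy)-4-methoxyphenyl]-3,5-dimethoxy-1a,7a-dihydro-7H-oxireno[2,3-b]chromen-7-one (racemic, cis-fused; one enantiomer drawn) | O=C1c2c(OCc3ccccc3)c(OC)c(OCc3ccccc3)c(OC)c2O[C@]2(c3cc(OCc4ccccc4)c(OC)cc3OCc3ccccc3)O[C@H]12
F0 | step 13 | none | none
A1 | alternative 1 | 5,7-bis(benzyloxy)-2-[2,5-bis(benzyloxy)-4-methoxyphenyl]-3-hydroxy-6,8-dimethoxychroman-4-one (diastereomer mixture) | COc1cc(OCc2ccccc2)c(cc1OCc1ccccc1)C1Oc2c(OC)c(OCc3ccccc3)c(OC)c(OCc3ccccc3)c2C(=O)C1O
A2 | alternative 1 | 2-[2,5-bis(benzyloxy)-4-methoxyphenyl]-2-[3,5-bis(benzyloxy)-2-formyl-4,6-dimethoxyphenoxy]acetaldehyde (racemic) | O=CC(Oc1c(OC)c(OCc2ccccc2)c(OC)c(OCc2ccccc2)c1C=O)c1cc(OCc2ccccc2)c(OC)cc1OCc1ccccc1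
A3 | alternative 2 | 5,7-bis(benzyloxy)-2-(2-hydroxy-4,5-dimethoxyphenyl)-3,6,8-trimethoxy-4H-chromen-4-one | COc1cc(O)c(cc1OC)-c1oc2c(OC)c(OCc3ccccc3)c(OC)c(OCc3ccccc3)c2c(=O)c1OC
A4 | alternative 2 | 5,7-bis(benzyloxy)-2-ethynyl-3,6,8-trimethoxy-4H-chromen-4-one | C#Cc1oc2c(OC)c(OCc3ccccc3)c(OC)c(OCc3ccccc3)c2c(=O)c1OC
A5 | alternative 2 | pentacarbonyl[methoxy(1-methoxyethenyl)methylidene]chromium, (CO)5Cr=C(OMe)C(OMe)=CH2 | COC(=C)C(OC)=[Cr](=C=O)(=C=O)(=C=O)(=C=O)=C=O
A6 | alternative 3 | 7-(benzyloxy)-2-[2,5-bis(benzyloxy)-4-methoxyphenyl]-5-bromo-3,6,8-trimethoxy-4H-chromen-4-one | COc1cc(OCc2ccccc2)c(cc1OCc1ccccc1)-c1oc2c(OC)c(OCc3ccccc3)c(OC)c(Br)c2c(=O)c1OC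
A7 | alternative 3 | 1-[4-(benzyloxy)-2,6-dibromo-3,5-dimethoxyphenyl]-3-[2,5-bis(benzyloxy)-4-methoxyphenyl]-2-methoxypropane-1,3-dione | COC(C(=O)c1c(Br)c(OC)c(OCc2ccccc2)c(OC)c1Br)C(=O)c1cc(OCc2ccccc2)c(OC)cc1OCc1ccccc1
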